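**Retrosynthetic overview**
1. The last step is global hydrogenolysis of seven benzyl ethers. Before it, the O3–acyl bond is disconnected to a tetra‑O‑benzyl 2,3‑cis‑flavan‑3‑ol and tri‑O‑benzylgallic acid.
2. The pyran C ring is the only ring built; rings A, B and D and the oxirane are bought. Its C4–C4a bond is made last, by a light‑driven radical C–H alkylation of ring A with the terminal oxirane carbon (net isomerisation of an aryl oxiranylmethyl ether).
3. O1–C2 comes from Mitsunobu inversion of an anti benzylic epoxy alcohol with 3,5‑bis(benzyloxy)phenol.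
4. C2 is set by chelation‑controlled reduction of an aryl oxiranyl ketone. C2–C1′ comes from the B‑ring aryllithium and the Weinreb amide of methyl (R)‑glycidate, which supplies C2, C3 and C4 and the C3 stereocentre.
5. The 4′‑OMe group is installed first, on 5‑bromopyrogallol.

Assumption: 5‑bromopyrogallol, methyl (R)‑glycidate (the L‑serine‑derived enantiomer), 3,5‑bis(benzyloxy)phenol and 3,4,5‑tris(benzyloxy)benzoic acid are catalogue items.

**Step 1**
Reactants: 1, 5‑bromobenzene‑1,2,3‑triol
Product: 2, 5‑bromo‑2‑methoxybenzene‑1,3‑diol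
Conditions: MeI (1.0 equiv), Li2CO3 (1.1 equiv), DMF, 40 °C, Ar
Reagents that add atoms: iodomethane, CI
Why: Williamson O‑methylation of the mono‑anion; the central OH is the most acidic because its phenoxide is hydrogen‑bonded by both flanking OH groups, the same logic as 4‑O‑alkylation of gallates.

**Step 2**
Reactants: 2
Product: 3, 1,3‑bis(benzyloxy)‑5‑bromo‑2‑methoxybenzene
Conditions: BnBr (2.3 equiv), K2CO3, DMF, 60 °C
Reagents that add atoms: benzyl bromide, BrCc1ccccc1
Why: Exhaustive Williamson benzylation of the two remaining phenols; the aryl bromide is inert.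

**Step 3**
Reactants: 4, methyl (2R)‑oxirane‑2‑carboxylate
Product: 5, (2R)‑N‑methoxy‑N‑methyloxirane‑2‑carboxamide
Conditions: MeNH(OMe)·HCl, LiHMDS, THF, −78 → −20 °C
Reagents that add atoms: N,O‑dimethylhydroxylamine (as HCl salt), CNOC
Why: Ester aminolysis by the lithium amide (Weinreb amide formation); no bond at the stereocentre is broken and the strained oxirane C–H does not enolise.

**Step 4**
Reactants: 3 and 5
Product: 6, [3,5‑bis(benzyloxy)‑4‑methoxyphenyl][(2R)‑oxiran‑2‑yl]methanone
Conditions: 3, n‑BuLi, THF, −78 °C; then 5, −78 °C; aq NH4Cl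
Reagents that add atoms: none (all atoms come from 3 and 5)
Why: Br–Li exchange followed by Weinreb ketone synthesis; the chelated tetrahedral intermediate stops at the ketone, and an unactivated epoxide is not opened by ArLi at −78 °C, so the (R) centre is carried through.

**Step 5**
Reactants: 6
Product: 7, (S)‑[3,5‑bis(benzyloxy)‑4‑methoxyphenyl][(2R)‑oxiran‑2‑yl]methanol (anti/erythro)
Conditions: Zn(BH4)2, Et2O, −30 → 0 °C
Reagents that add atoms: none
Why: Chelation‑controlled (Cram‑chelate) hydride reduction; Zn2+ holds the carbonyl and oxirane oxygens syn‑periplanar and hydride enters from the face bearing the oxirane C–H, so the purchased (R) centre sets the new carbinol as (S) (anti; expected dr ≥ 9:1, minor isomer removed by chromatography).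

**Step 6**
Reactants: 7 and 8, 3,5‑bis(benzyloxy)phenol
Product: 9, (2R)‑2‑{(R)‑[3,5‑bis(benzyloxy)phenoxy][3,5‑bis(benzyloxy)‑4‑methoxyphenyl]methyl}oxirane
Conditions: PPh3, DIAD, toluene, 0 °C → rt
Reagents that add atoms: none (the aryloxy group comes from 8)
Why: Mitsunobu etherification with SN2 inversion (S → R at C2, placing O1 and O3 syn, which is 2,3‑cis after ring closure); the adjacent oxirane and the two meta‑alkoxy groups disfavour a benzylic cation, and the epoxide and benzyl ethers are inert.

**Step 7**
Reactants: 9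
Product: 10, (2R,3R)‑5,7‑bis(benzyloxy)‑2‑[3,5‑bis(benzyloxy)‑4‑methoxyphenyl]‑3,4‑dihydro‑2H‑chromen‑3‑ol
Conditions: 10‑phenylphenothiazine (PTH, 5 mol %), LiI (30 mol %), AcOH (30 mol %), MeCN–EtOAc 2:1 (0.03 M), 390 nm LEDs, 35 °C, degassed
Reagents that add atoms: none (isomerisation)
Why: Proposed new method: iodide‑relay photoredox cycloisomerisation of an aryl oxiranylmethyl ether, in which (i) LiI/AcOH opens the epoxide by SN2 at the terminal CH2 to the iodohydrin, leaving C3–O untouched, (ii) excited PTH (E* ≈ −2.1 V) cleaves the C–I bond, (iii) the primary C4 radical attacks an ortho carbon of the phloroglucinol‑type ring in a six‑membered homolytic aromatic substitution, where the two ortho sites are equivalent, the spin lands on three O‑bearing carbons, and ipso attack gains no such stabilisation, (iv) PTH•+ (or I2 formed in situ) oxidises the cyclohexadienyl radical and acetate removes the proton, regenerating PTH, I− and AcOH, so the C4–C4a bond and the C ring form under near‑neutral conditions that never ionise the benzylic C2–O1 bond or touch either stereocentre; the closest known reactions are photoredox intramolecular arene C–H alkylation with alkyl iodides or redox‑active esters, the in‑situ iodohydrin relay of nickel/photoredox epoxide arylation, and titanocene‑catalysed radical arylation of epoxides, which cleaves the other C–O bond and would destroy C3.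

**Step 8**
Reactants: 10 and 11, 3,4,5‑tris(benzyloxy)benzoic acid
Product: 12, (2R,3R)‑5,7‑bis(benzyloxy)‑2‑[3,5‑bis(benzyloxy)‑4‑methoxyphenyl]chroman‑3‑yl 3,4,5‑tris(benzyloxy)benzoate
Conditions: 11, (COCl)2, cat. DMF, CH2Cl2; concentrate; then 10, DMAP, CH2Cl2, rt
Reagents that add atoms: none (the acyl group comes from 11)
Why: DMAP‑catalysed acylation of the only free OH (the axial 3‑OH) with the acid chloride; the C3–O bond is not broken, so configuration is retained.

**Step 9**
Reactants: 12
Product: 13, 4′‑O‑methyl‑(−)‑epigallocatechin‑3‑O‑gallate (target)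
Conditions: H2 (1 atm), 20 % Pd(OH)2/C, THF–MeOH 1:1, rt; work up under Ar
Reagents that add atoms: none
Why: Catalytic hydrogenolysis removes all seven O‑benzyl groups, while the methyl ether, the ester and the cyclic C2–O1 ether persist, as is standard for benzylated catechin gallates; neither stereocentre is affected.

**Compound list**
1 | 5‑bromobenzene‑1,2,3‑triol | Oc1cc(Br)cc(O)c1O | starting material
2 | 5‑bromo‑2‑methoxybenzene‑1,3‑diol | COc1c(O)cc(Br)cc1O | intermediate
3 | 1,3‑bis(benzyloxy)‑5‑bromo‑2‑methoxybenzene | COc1c(OCc2ccccc2)cc(Br)cc1OCc3ccccc3 | intermediate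
4 | methyl (2R)‑oxirane‑2‑carboxylate | COC(=O)[C@H]1CO1 | starting material
5 | (2R)‑N‑methoxy‑N‑methyloxirane‑2‑carboxamide | CON(C)C(=O)[C@H]1CO1 | intermediate
6 | [3,5‑bis(benzyloxy)‑4‑methoxyphenyl][(2R)‑oxiran‑2‑yl]methanone | COc1c(OCc2ccccc2)cc(C(=O)[C@H]3CO3)cc1OCc4ccccc4 | intermediate
7 | (S)‑[3,5‑bis(benzyloxy)‑4‑methoxyphenyl][(2R)‑oxiran‑2‑yl]methanol | COc1c(OCc2ccccc2)cc([C@H](O)[C@H]3CO3)cc1OCc4ccccc4 | intermediate
8 | 3,5‑bis(benzyloxy)phenol | Oc1cc(OCc2ccccc2)cc(OCc3ccccc3)c1 | starting material
9 | (2R)‑2‑{(R)‑[3,5‑bis(benzyloxy)phenoxy][3,5‑bis(benzyloxy)‑4‑methoxyphenyl]methyl}oxirane | COc1c(OCc2ccccc2)cc([C@@H](Oc3cc(OCc4ccccc4)cc(OCc5ccccc5)c3)[C@H]6CO6)cc1OCc7ccccc7 | intermediate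
10 | (2R,3R)‑5,7‑bis(benzyloxy)‑2‑[3,5‑bis(benzyloxy)‑4‑methoxyphenyl]chroman‑3‑ol | COc1c(OCc2ccccc2)cc([C@H]3Oc4cc(OCc5ccccc5)cc(OCc6ccccc6)c4C[C@H]3O)cc1OCc7ccccc7 | intermediate
11 | 3,4,5‑tris(benzyloxy)benzoic acid | OC(=O)c1cc(OCc2ccccc2)c(OCc3ccccc3)c(OCc4ccccc4)c1 | starting material
12 | hepta‑O‑benzyl‑4′‑O‑methyl‑EGCG | COc1c(OCc2ccccc2)cc([C@H]3Oc4cc(OCc5ccccc5)cc(OCc6ccccc6)c4C[C@H]3OC(=O)c7cc(OCc8ccccc8)c(OCc9ccccc9)c(OCc%10ccccc%10)c7)cc1OCc%11ccccc%11 | intermediate
13 | 4′‑O‑methylepigallocatechin‑3‑O‑gallate | COc1c(O)cc([C@H]2Oc3cc(O)cc(O)c3C[C@H]2OC(=O)c2cc(O)c(O)c(O)c2)cc1O | target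

**Totals**
Total steps: 9. Longest linear sequence: 8 (steps 1, 2, 4, 5, 6, 7, 8, 9).

**Steps most likely to fail**
1. **Step 7 (proposed new step).** The risks are slow cyclisation of a nucleophilic primary radical onto an electron‑rich arene, hydrodeiodination, and poor HI turnover.
   Fallback (known chemistry, polar instead of radical):
   - Run step 6 with 3,5‑bis(benzyloxy)‑2‑iodophenol.
   - Open the oxirane to the bromohydrin and silylate O3.
   - Close C4–C4a by iodine–metal exchange and intramolecular SN2 alkylation, then desilylate. This is the established aryl‑metal pyran annulation for flavan‑3‑ols.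
2. **Step 5.** The risk is insufficient anti selectivity for an aryl oxiranyl ketone.
   Fallback (C2 set in a C–C bond‑forming step instead of by hydride delivery):
   - Add the aryl‑titanium reagent from 3 to (R)‑2,3‑O‑isopropylideneglyceraldehyde (NaIO4 cleavage of D‑mannitol diacetonide), a Felkin–Anh anti addition.
   - Carry out the Mitsunobu reaction on the acetonide.
   - Hydrolyse, then convert the primary OH to the iodide (I2, PPh3, imidazole). This iodohydrin enters the step 7 photocyclisation directly.
3. **Step 1.** The risk is only moderate selectivity for the central OH of 5‑bromopyrogallol.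
   Fallback (buy the methyl ether already in place): methyl 3,5‑dihydroxy‑4‑methoxybenzoate → benzylation → saponification → Curtius rearrangement to the aniline → Sandmeyer bromination to 3. This is regiochemically unambiguous but longer.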